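## Analysis of the target

The target (34) is a 2,3,4,7-tetrahydrooxepine: a seven-membered ring of O1 and the carbons C2 to C7 with one endocyclic alkene, C5=C6. C2 is fully substituted and carries the ring oxygen, the free carboxylic acid, ring carbon C3 and a CH2–C(=O) arm that ends in a 2,5-dihydroxyphenyl ketone. C6 carries a (3E)-5-hydroxy-4-methylpent-3-enyl chain, and C7 is an allylic OCH2 group. C2 (R) is the only stereocentre, so no relative configuration has to be controlled; the other stereochemical element is the E geometry of the side-chain alkene, while the ring alkene is cis by necessity. The aryl ketone sits β to the ring oxygen, so base (and hot acid) can open the ring by retro-oxa-Michael elimination, after which the free ortho phenol could close a chromanone. The hydroquinone is oxidised by air, and the primary allylic alcohol and two trisubstituted alkenes limit the use of strong acid and electrophilic oxidants. The difficulty is an oxygen-bearing quaternary stereocentre that is part of a seven-membered ether: closing that ring by C–O bond formation at a tertiary carbon would be slow and hard to render enantioselective. The strategy rests on the observation that, without O1, the atoms C2 to C7 form a six-membered carbocycle, a cyclohexanone with its carbonyl at C7 and C2 as the α-quaternary carbon of a β-keto ester. The configuration of C2 can therefore be set in a C–C bond formation and the oxygen inserted afterwards.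

## Retrosynthetic reasoning

34 from 33. The acid, the two phenols and the allylic alcohol are unmasked together in the last step from the tert-butyl ester and three methoxymethyl ethers of 33. The hydroquinone and the base-sensitive β-alkoxy ketone should be exposed as late as possible, and an ester cleaved by acid avoids any saponification.

33 from 28 and 30. The bond between the ketone carbon and the arene is cut. The arene becomes the aryllithium 31, made by ortho-lithiation of the symmetrical bis-ether 30 (one step from hydroquinone 29). The acyl partner is the N-methoxy-N-methylamide 28. This cut is chosen because the adduct 32 keeps the carbonyl masked until the quench, so the β-alkoxy ketone never meets the organolithium.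

28 back to 23. The amide comes from the acid 26, which comes from the primary alcohol 24 and its silyl ether 23. These are oxidation-level changes on a two-carbon arm whose terminal oxygen has been carried, protected, from the start.

23 from 19. The two hydrogens on C7 replace a carbonyl oxygen: the ether 23 is traced to the acetoxy ether 21 and this to the unsaturated lactone 19. The carbonyl is removed only here because it is what the ring expansion leaves behind and what activates C6 in the steps before.

19 from 14 and 17. The C6–C1′ bond is cut as an sp2–sp3 cross-coupling between the iodo lactone 14 and the alkylzinc 18 derived from bromide 17. The E-allylic oxygen of the chain is installed on the small fragment (15 to 16 to 17), where an allylic oxidation has only one alkene to choose from.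

14 back to 9. The iodine and the C5=C6 alkene are removed in turn: 14 from the unsaturated lactone 13, and 13 from the saturated lactone 9 through the selenide 11. All of this relies on the acidity of C6–H next to the lactone carbonyl; the tert-butyl ester on C2 has no α-hydrogen and cannot compete.

9 from 7 (key disconnection). O1 is excised: the O1–C2 and O1–C7 bonds are replaced by a C2–C7 bond, which turns the ε-lactone 9 into the cyclohexanone 7. The forward reaction has to insert one oxygen atom on the quaternary side of the ketone with retention at C2. The gain is that the ring is made by a one-atom enlargement of a six-membered ring and that the C–O stereocentre is derived from a C–C stereocentre.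

7 from 1 and 2. The silyloxyethyl arm of 7 is an allyl group shortened by one carbon (7 from 6 from 5 from 3), and 3 is the product of an enantioselective allylation of the commercial β-keto ester 1 with allyl acetate 2. The alkene has to be cleaved before the peracid step, and the silyl group is chosen as tert-butyldiphenylsilyl so that it withstands the acid set free in that step and the Lewis acid used later.

## Alternatives that were turned down

Alternative 1: Here the aryl ketone is not made from an aryl anion and an acyl donor. The bond between the ketone carbon and the arene and the bond between the neighbouring ring carbon and its phenolic oxygen are cut together, which leads back to the carboxylic acid A2 (the same compound as 26) and an aryne. In the forward step fluoride releases the aryne from the ortho-silylaryl triflate A3; the carboxylate of A2 adds through oxygen, the aryl anion attacks the acyl carbon, and the four-membered intermediate opens to the ortho-hydroxyaryl ketone A1. No ring is closed.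
- For it: the ketone comes in one step from the acid, no organolithium meets the β-alkoxy carbonyl unit, and the ortho oxygen arrives as the free phenol.
- Against it: it is an end-game device and leaves the real problems, the oxygen-bearing quaternary C2 and the seven-membered ring, to whatever route delivers A2. The aryne is unsymmetrical, so a bromine atom must be carried to steer the addition and must later be removed reductively in the presence of two alkenes and an allylic ether. A3 is a crowded tetrasubstituted arene needing several steps, whereas 30 is one step from 29 and has four equivalent positions. Attack of the aryl anion on a hindered carboxyl carbon competes with simple protonation to the aryl ester. The ortho-hydroxyaryl ketone is unmasked at least two steps before the end, so debromination and deprotection run on a compound already able to open and re-close to a chromanone.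
- Comparison: from the acid to the ketone the aryne step is stronger (one step against steps 16 and 18). The chosen strategy offers in exchange a plan for the ring and the stereocentre, a symmetrical arene, and phenols that stay masked until the last step.

Alternative 2: The ring is opened at O1–C2. The precursor is the acyclic (Z)-allylic alcohol A5, in which C2 is the β-carbon of an (E)-aroylacrylate. A chiral bifunctional catalyst (a strongly basic iminophosphorane tethered to a thiourea) is to guide the C7 hydroxyl onto C2, closing the oxepine and setting the quaternary stereocentre in one step to give A4, the same compound as 33.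
- For it: it follows the likely biosynthesis, ring and stereocentre come from one catalytic step at the very end, and A5 can be assembled convergently. On step economy and convergence it is stronger than the chosen plan.
- Against it: the closure is a 7-exo-trig addition of a weakly nucleophilic primary alcohol to a β,β-disubstituted acceptor, slow for both entropic and steric reasons. The addition is reversible, so the closed form is not guaranteed by thermodynamics and kinetic enantioselectivity can leak away through the retro reaction under the same base. The catalyst must tell apart the faces of a trisubstituted alkene while the nucleophile hangs on a flexible six-atom tether, which gives little basis for face control. The C5=C6 alkene of A5 has to be built with Z geometry, which the ring enforces in the chosen route.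
- Comparison: the chosen strategy is longer but separates the two problems. C2 is fixed in a well-understood C–C bond formation (step 1), and the oxygen is then inserted by an irreversible migration that cannot racemise C2 and involves no medium-ring cyclisation.

Alternative 3: The ring is cut at C4–C5 and C6–C7, so that C5 and C6 come from an alkyne and O1, C2, C3, C4 and C7 from a five-membered enol ether. An alkylaluminium chloride Lewis acid is to promote [2+2] cycloaddition of methyl propiolate A8 to the enol ether of the 2,3-dihydrofuran A7; the fused cyclobutene then opens at the shared bond and releases the 2,3-dihydrooxepine A6, a two-carbon ring expansion.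
- For it: the quaternary centre is set in a five-membered ring, the seven-membered ring arises without a medium-ring cyclisation, and C6 receives a carbon substituent in the same step. On this last point it is stronger than the chosen plan, which needs steps 7, 8 and 11 to functionalise C6.
- Against it: A6 is a dienyl ether with C4=C5 and C6=C7 double bonds, so one alkene must be removed and the other moved to C5=C6, a redox and isomerisation problem with no obvious selective answer. The C6 ester must be reduced and extended by four carbons. The enantioenriched dihydrofuran A7 is itself a multistep target that poses the same stereochemical question. An enol ether and a tert-butyl ester must survive a strong Lewis acid, with polymerisation as the obvious competitor.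
- Comparison: both plans are ring expansions. The chosen one inserts one atom, leaves exactly one functional group (the C7 carbonyl) that first activates C6 and is then removed in two steps, and starts from a commercial β-keto ester.

Key step: step 5

Assumption: the (1R,2R)-configured ligand of step 1 is taken to deliver the (1S) keto ester 3; should the sense of induction be the reverse, the enantiomeric ligand is used and nothing else changes.

Abbreviations used in the steps: TBDPS = tert-butyldiphenylsilyl; MOM = methoxymethyl.

## Route

Step 1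
Reactants: 1 tert-butyl 2-oxocyclohexane-1-carboxylate; 2 allyl acetate (prop-2-en-1-yl acetate)
Product: 3 tert-butyl (1S)-2-oxo-1-(prop-2-en-1-yl)cyclohexane-1-carboxylate
Conditions: [Pd(C3H5)Cl]2 (cat.), (1R,2R)-N,N′-bis[2-(diphenylphosphanyl)benzoyl]cyclohexane-1,2-diamine (cat.), tetramethylguanidine, toluene, 0 °C
Reagents that add atoms: none
Why: Tsuji–Trost asymmetric allylic alkylation: zerovalent palladium ionises 2 to a π-allyl complex, which is attacked by the guanidinium enolate of 1. The chiral pocket of the diphosphine differentiates the enantiotopic faces of the tetrasubstituted enolate and so sets the quaternary stereocentre.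

Step 2
Reactants: 3 tert-butyl (1S)-2-oxo-1-(prop-2-en-1-yl)cyclohexane-1-carboxylate
Product: 5 tert-butyl (1S)-2-oxo-1-(2-oxoethyl)cyclohexane-1-carboxylate, via secondary ozonide 4 (not isolated)
Conditions: O3, CH2Cl2, −78 °C; then PPh3, −78 °C → rt
Reagents that add atoms: ozone, [O-][O+]=O
Why: Ozonolysis (cycloaddition, cycloreversion and recombination to the 1,2,4-trioxolane, then reduction by the phosphine) cleaves the only alkene and shortens the allyl group to the two-carbon aldehyde arm. The ketone, the ester and the quaternary centre are not touched.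

Step 3
Reactants: 5 tert-butyl (1S)-2-oxo-1-(2-oxoethyl)cyclohexane-1-carboxylate
Product: 6 tert-butyl (1S)-1-(2-hydroxyethyl)-2-oxocyclohexane-1-carboxylate
Conditions: NaBH(OAc)3, AcOH, THF, rt → 40 °C
Reagents that add atoms: none
Why: Chemoselective hydride reduction: triacetoxyborohydride is a weak hydride donor that reduces aldehydes but should leave a ketone alone, here one that is also hindered by the adjacent quaternary carbon.

Step 4
Reactants: 6 tert-butyl (1S)-1-(2-hydroxyethyl)-2-oxocyclohexane-1-carboxylate
Product: 7 tert-butyl (1S)-1-[2-(TBDPS-oxy)ethyl]-2-oxocyclohexane-1-carboxylate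
Conditions: tBuPh2SiCl, imidazole, CH2Cl2, 0 °C → rt
Reagents that add atoms: tert-butyl(chloro)diphenylsilane, CC(C)(C)[Si](Cl)(c1ccccc1)c1ccccc1
Why: Standard silylation of a primary alcohol. The bulky, acid-stable TBDPS group is chosen because CF3CO2H is liberated in the next step and BF3·OEt2 is used in step 13.

Step 5
Reactants: 7 tert-butyl (1S)-1-[2-(TBDPS-oxy)ethyl]-2-oxocyclohexane-1-carboxylate
Product: 9 tert-butyl (2R)-2-[2-(TBDPS-oxy)ethyl]-7-oxooxepane-2-carboxylate, via Criegee adduct 8 (not isolated)
Conditions: (CF3CO)2O, urea·H2O2, Na2HPO4, CH2Cl2, 0 °C → rt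
Reagents that add atoms: trifluoroperacetic acid, OOC(=O)C(F)(F)F (made in the flask from trifluoroacetic anhydride, O=C(OC(=O)C(F)(F)F)C(F)(F)F, and urea–hydrogen peroxide, NC(N)=O.OO)
Why: Baeyer–Villiger oxidation: CF3CO3H adds to the ketone carbon (C7 of the future oxepane) to give the Criegee adduct 8, and the C2–C7 bond lying antiperiplanar to the O–O bond shifts from carbon to the proximal oxygen as trifluoroacetate leaves, so that O1 is inserted and both ring C–O bonds (O1–C2 and O1–C7) are made in one event. The closest known reaction type is the Baeyer–Villiger oxidation of α,α-disubstituted cyclic β-keto esters, in which the fully substituted α-carbon migrates. The seven-membered lactone is closed by enlargement of a preformed six-membered ring through a 1,2-shift, not by an end-to-end cyclisation, so no medium-ring entropy has to be paid. No stereocentre is created: C2 migrates with retention because the shift is concerted and suprafacial, and the change of descriptor from 1S in 7 to 2R in 9 reflects only the new substituent priorities. The selectivity needed is migration of C2 in preference to the C6 methylene; C2 is the more substituted carbon and better supports the electron-deficient transition state, which should outweigh the inductive pull of its ester, and in the chair adduct the C2–C7 bond can readily reach the antiperiplanar arrangement. The strongly electrophilic peracid is needed because the ketone is hindered and electron-poor; Na2HPO4 takes up CF3CO2H so that the tert-butyl ester and the silyl ether survive. No alkene is present at this stage that could be epoxidised.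

Step 6
Reactants: 9 tert-butyl (2R)-2-[2-(TBDPS-oxy)ethyl]-7-oxooxepane-2-carboxylate
Product: 11 tert-butyl (2R)-2-[2-(TBDPS-oxy)ethyl]-7-oxo-6-(phenylselanyl)oxepane-2-carboxylate (both C6 epimers), via lithium enolate 10 (not isolated)
Conditions: LiN(iPr)2, THF, −78 °C; then PhSeBr, −78 °C
Reagents that add atoms: phenylselanyl bromide, Br[Se]c1ccccc1
Why: Enolate selenenylation: the only acidic C–H of 9 is on C6, because the tert-butyl ester has no α-hydrogen, so one enolate forms and is selenenylated at carbon. The low temperature keeps the enolate from attacking the hindered ester.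

Step 7
Reactants: 11 tert-butyl (2R)-2-[2-(TBDPS-oxy)ethyl]-7-oxo-6-(phenylselanyl)oxepane-2-carboxylate
Product: 13 tert-butyl (2R)-2-[2-(TBDPS-oxy)ethyl]-7-oxo-2,3,4,7-tetrahydrooxepine-2-carboxylate, via selenoxide 12 (not isolated)
Conditions: 30% H2O2, pyridine, CH2Cl2, 0 °C → rt
Reagents that add atoms: none
Why: Selenoxide syn-elimination: the only β-hydrogens are on C5, so the C5=C6 alkene conjugated with the lactone is the single possible product, and the ring fixes its cis geometry.

Step 8
Reactants: 13 tert-butyl (2R)-2-[2-(TBDPS-oxy)ethyl]-7-oxo-2,3,4,7-tetrahydrooxepine-2-carboxylate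
Product: 14 tert-butyl (2R)-2-[2-(TBDPS-oxy)ethyl]-6-iodo-7-oxo-2,3,4,7-tetrahydrooxepine-2-carboxylate
Conditions: I2, pyridine, 4-(dimethylamino)pyridine (cat.), CH2Cl2, rt → 40 °C
Reagents that add atoms: iodine, II
Why: α-Iodination of a conjugated carbonyl compound by addition–elimination: the amine adds to C5, the resulting enolate is iodinated at C6, and loss of the amine restores the alkene. No other alkene or enolisable position is present.

Step 9
Reactants: 15 5-bromo-2-methylpent-2-ene
Product: 16 (2E)-5-bromo-2-methylpent-2-en-1-ol
Conditions: SeO2 (cat.), tBuOOH, salicylic acid (cat.), CH2Cl2, rt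
Reagents that add atoms: selenium dioxide, O=[Se]=O; tert-butyl hydroperoxide, CC(C)(C)OO
Why: SeO2 allylic oxidation (ene reaction, then [2,3]-sigmatropic shift) is known to attack the E-methyl group of a gem-dimethyl alkene terminus and so should give the (E)-allylic alcohol. The catalytic protocol limits over-oxidation, and the primary bromide is inert.

Step 10
Reactants: 16 (2E)-5-bromo-2-methylpent-2-en-1-ol
Product: 17 (2E)-5-bromo-1-(MOM-oxy)-2-methylpent-2-ene
Conditions: MeOCH2Cl, iPr2NEt, CH2Cl2, 0 °C → rt
Reagents that add atoms: chloromethyl methyl ether, COCCl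
Why: Alkoxymethylation of the primary alcohol under a non-nucleophilic amine base. The MOM ether tolerates organozinc, hydride, Lewis acid at low temperature and fluoride, and falls to acid in the last step.

Step 11
Reactants: 14 tert-butyl (2R)-2-[2-(TBDPS-oxy)ethyl]-6-iodo-7-oxo-2,3,4,7-tetrahydrooxepine-2-carboxylate; 17 (2E)-5-bromo-1-(MOM-oxy)-2-methylpent-2-ene
Product: 19 tert-butyl (2R)-2-[2-(TBDPS-oxy)ethyl]-6-[(3E)-5-(MOM-oxy)-4-methylpent-3-en-1-yl]-7-oxo-2,3,4,7-tetrahydrooxepine-2-carboxylate, via alkylzinc bromide 18 (not isolated)
Conditions: 17, Zn dust (activated), LiCl, THF, 50 °C; then 14, Pd(OAc)2 (cat.), 2-dicyclohexylphosphino-2′,6′-dimethoxybiphenyl (cat.), THF, rt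
Reagents that add atoms: none
Why: Negishi coupling: LiCl-assisted insertion of zinc into the primary C–Br bond gives an alkylzinc that tolerates the esters, and it transmetalates to the palladium complex formed by oxidative addition of zerovalent palladium to the electron-poor C6–I bond. The bulky biarylphosphine favours reductive elimination over β-hydride elimination, and both alkene geometries are retained.

Step 12
Reactants: 19 tert-butyl (2R)-2-[2-(TBDPS-oxy)ethyl]-6-[(3E)-5-(MOM-oxy)-4-methylpent-3-en-1-yl]-7-oxo-2,3,4,7-tetrahydrooxepine-2-carboxylate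
Product: 21 tert-butyl (2R)-7-acetoxy-2-[2-(TBDPS-oxy)ethyl]-6-[(3E)-5-(MOM-oxy)-4-methylpent-3-en-1-yl]-2,3,4,7-tetrahydrooxepine-2-carboxylate (both C7 epimers), via aluminium hemiacetal 20 (not isolated)
Conditions: iBu2AlH, CH2Cl2, −78 °C; then pyridine, 4-(dimethylamino)pyridine, Ac2O, −78 → −20 °C
Reagents that add atoms: acetic anhydride, CC(=O)OC(C)=O
Why: Reductive acetylation of a lactone: iBu2AlH should add once to the more Lewis-basic, less hindered conjugated lactone carbonyl and leave the neopentyl-type tert-butyl ester. Acetylating the aluminium hemiacetal in the flask fixes the ring-closed form, which matters because a free seven-membered lactol would open to the hydroxy aldehyde.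

Step 13
Reactants: 21 tert-butyl (2R)-7-acetoxy-2-[2-(TBDPS-oxy)ethyl]-6-[(3E)-5-(MOM-oxy)-4-methylpent-3-en-1-yl]-2,3,4,7-tetrahydrooxepine-2-carboxylate
Product: 23 tert-butyl (2R)-2-[2-(TBDPS-oxy)ethyl]-6-[(3E)-5-(MOM-oxy)-4-methylpent-3-en-1-yl]-2,3,4,7-tetrahydrooxepine-2-carboxylate, via oxocarbenium ion 22 (not isolated)
Conditions: Et3SiH, BF3·OEt2, CH2Cl2, −78 °C
Reagents that add atoms: none
Why: Ionic reduction of an acetoxy ether: BF3·OEt2 ionises the acetate to an alkene-conjugated oxocarbenium ion and Et3SiH delivers hydride to C7, the carbon next to oxygen, as in silane reductions of unsaturated glycosyl donors. The low temperature should spare the tert-butyl ester, the MOM ether and the silyl ether.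

Step 14
Reactants: 23 tert-butyl (2R)-2-[2-(TBDPS-oxy)ethyl]-6-[(3E)-5-(MOM-oxy)-4-methylpent-3-en-1-yl]-2,3,4,7-tetrahydrooxepine-2-carboxylate
Product: 24 tert-butyl (2R)-2-(2-hydroxyethyl)-6-[(3E)-5-(MOM-oxy)-4-methylpent-3-en-1-yl]-2,3,4,7-tetrahydrooxepine-2-carboxylate
Conditions: Bu4NF, AcOH, THF, 0 °C → rt
Reagents that add atoms: none
Why: Fluoride-mediated desilylation. Acetic acid buffers the alkoxide so that it does not lactonise onto the neighbouring tert-butyl ester, and the MOM ether is inert.

Step 15
Reactants: 24 tert-butyl (2R)-2-(2-hydroxyethyl)-6-[(3E)-5-(MOM-oxy)-4-methylpent-3-en-1-yl]-2,3,4,7-tetrahydrooxepine-2-carboxylate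
Product: 26 2-[(2R)-2-(tert-butoxycarbonyl)-6-[(3E)-5-(MOM-oxy)-4-methylpent-3-en-1-yl]-2,3,4,7-tetrahydrooxepin-2-yl]acetic acid, via aldehyde 25 (not isolated)
Conditions: 2,2,6,6-tetramethylpiperidin-1-oxyl (cat.), PhI(OAc)2, MeCN/H2O, rt
Reagents that add atoms: water, O
Why: Oxoammonium-mediated oxidation: the primary alcohol is oxidised to the aldehyde, whose hydrate is oxidised on to the acid in the aqueous medium. The alkenes, the allylic ether and the acetal tolerate these near-neutral conditions, and the β-alkoxy aldehyde never meets base.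

Step 16
Reactants: 26 2-[(2R)-2-(tert-butoxycarbonyl)-6-[(3E)-5-(MOM-oxy)-4-methylpent-3-en-1-yl]-2,3,4,7-tetrahydrooxepin-2-yl]acetic acid
Product: 28 tert-butyl (2R)-2-{2-[methoxy(methyl)amino]-2-oxoethyl}-6-[(3E)-5-(MOM-oxy)-4-methylpent-3-en-1-yl]-2,3,4,7-tetrahydrooxepine-2-carboxylate, via acyl imidazole 27 (not isolated)
Conditions: 1,1′-carbonyldiimidazole, CH2Cl2, rt; then MeNHOMe·HCl, rt
Reagents that add atoms: N,O-dimethylhydroxylamine hydrochloride, CNOC.Cl
Why: Amide formation through the acyl imidazole is a standard, strong-base-free way to an N-methoxy-N-methylamide (Weinreb amide).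

Step 17
Reactants: 29 hydroquinone (benzene-1,4-diol)
Product: 30 1,4-bis(MOM-oxy)benzene
Conditions: NaH, MeOCH2Cl, DMF, 0 °C → rt
Reagents that add atoms: chloromethyl methyl ether, COCCl
Why: Double O-alkylation of the phenoxides. The MOM groups later direct ortho-lithiation and are cleaved by the acid of the last step.

Step 18
Reactants: 28 tert-butyl (2R)-2-{2-[methoxy(methyl)amino]-2-oxoethyl}-6-[(3E)-5-(MOM-oxy)-4-methylpent-3-en-1-yl]-2,3,4,7-tetrahydrooxepine-2-carboxylate; 30 1,4-bis(MOM-oxy)benzene
Product: 33 tert-butyl (2R)-2-{2-[2,5-bis(MOM-oxy)phenyl]-2-oxoethyl}-6-[(3E)-5-(MOM-oxy)-4-methylpent-3-en-1-yl]-2,3,4,7-tetrahydrooxepine-2-carboxylate, via aryllithium 31 (not isolated), via tetrahedral adduct 32 (not isolated)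
Conditions: 30, n-BuLi, TMEDA, THF, 0 °C; then 28, −78 → −20 °C; aq. NH4Cl
Reagents that add atoms: none
Why: Directed ortho-metalation of 30 (all four ring positions are equivalent) gives 31, which adds to the amide to form the chelated adduct 32. This adduct releases the ketone only on quench, so neither over-addition nor base-induced ring opening of the β-alkoxy ketone should occur, and the hindered tert-butyl ester should be left.

Step 19
Reactants: 33 tert-butyl (2R)-2-{2-[2,5-bis(MOM-oxy)phenyl]-2-oxoethyl}-6-[(3E)-5-(MOM-oxy)-4-methylpent-3-en-1-yl]-2,3,4,7-tetrahydrooxepine-2-carboxylate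
Product: 34 (2R)-2-[2-(2,5-dihydroxyphenyl)-2-oxoethyl]-6-[(3E)-5-hydroxy-4-methylpent-3-en-1-yl]-2,3,4,7-tetrahydrooxepine-2-carboxylic acid
Conditions: CF3CO2H/CH2Cl2/H2O, 0 °C → rt, under argon; then brief aq. NaHCO3/MeOH, 0 °C, and acidification to pH 3
Reagents that add atoms: none
Why: Global acidolysis: the tert-butyl ester loses isobutene and the three MOM acetals are hydrolysed. Water traps the cations and limits trifluoroacetylation of the allylic alcohol (any such ester is removed in the short bicarbonate wash); silane scavengers are avoided because they would reduce the aryl ketone under acid, and air is excluded to protect the hydroquinone.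

## Compound list

1 | tert-butyl 2-oxocyclohexane-1-carboxylate | O=C1CCCCC1C(=O)OC(C)(C)C | starting material
2 | allyl acetate (prop-2-en-1-yl acetate) | CC(=O)OCC=C | starting material
3 | tert-butyl (1S)-2-oxo-1-(prop-2-en-1-yl)cyclohexane-1-carboxylate | O=C1CCCC[C@@]1(CC=C)C(=O)OC(C)(C)C | intermediate
4 | tert-butyl (1S)-2-oxo-1-[(1,2,4-trioxolan-3-yl)methyl]cyclohexane-1-carboxylate (secondary ozonide) | O=C1CCCC[C@@]1(CC2OCOO2)C(=O)OC(C)(C)C | intermediate (not isolated)
5 | tert-butyl (1S)-2-oxo-1-(2-oxoethyl)cyclohexane-1-carboxylate | O=C1CCCC[C@@]1(CC=O)C(=O)OC(C)(C)C | intermediate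
6 | tert-butyl (1S)-1-(2-hydroxyethyl)-2-oxocyclohexane-1-carboxylate | O=C1CCCC[C@@]1(CCO)C(=O)OC(C)(C)C | intermediate
7 | tert-butyl (1S)-1-[2-(tert-butyldiphenylsilyloxy)ethyl]-2-oxocyclohexane-1-carboxylate | O=C1CCCC[C@@]1(CCO[Si](c2ccccc2)(c2ccccc2)C(C)(C)C)C(=O)OC(C)(C)C | intermediate
8 | tert-butyl (1S)-1-[2-(tert-butyldiphenylsilyloxy)ethyl]-2-hydroxy-2-[(trifluoroacetyl)peroxy]cyclohexane-1-carboxylate (Criegee adduct) | OC1(OOC(=O)C(F)(F)F)CCCC[C@@]1(CCO[Si](c2ccccc2)(c2ccccc2)C(C)(C)C)C(=O)OC(C)(C)C | intermediate (not isolated)
9 | tert-butyl (2R)-2-[2-(tert-butyldiphenylsilyloxy)ethyl]-7-oxooxepane-2-carboxylate | O=C1CCCC[C@@](CCO[Si](c2ccccc2)(c2ccccc2)C(C)(C)C)(C(=O)OC(C)(C)C)O1 | intermediate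
10 | tert-butyl (2R)-2-[2-(tert-butyldiphenylsilyloxy)ethyl]-7-(lithiooxy)-2,3,4,5-tetrahydrooxepine-2-carboxylate (lithium enolate of 9) | [Li]OC1=CCCC[C@@](CCO[Si](c2ccccc2)(c2ccccc2)C(C)(C)C)(C(=O)OC(C)(C)C)O1 | intermediate (not isolated)
11 | tert-butyl (2R)-2-[2-(tert-butyldiphenylsilyloxy)ethyl]-7-oxo-6-(phenylselanyl)oxepane-2-carboxylate | O=C1C([Se]c2ccccc2)CCC[C@@](CCO[Si](c2ccccc2)(c2ccccc2)C(C)(C)C)(C(=O)OC(C)(C)C)O1 | intermediate
12 | tert-butyl (2R)-2-[2-(tert-butyldiphenylsilyloxy)ethyl]-7-oxo-6-(phenylseleninyl)oxepane-2-carboxylate (selenoxide) | O=C1C([Se](=O)c2ccccc2)CCC[C@@](CCO[Si](c2ccccc2)(c2ccccc2)C(C)(C)C)(C(=O)OC(C)(C)C)O1 | intermediate (not isolated)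
13 | tert-butyl (2R)-2-[2-(tert-butyldiphenylsilyloxy)ethyl]-7-oxo-2,3,4,7-tetrahydrooxepine-2-carboxylate | O=C1C=CCC[C@@](CCO[Si](c2ccccc2)(c2ccccc2)C(C)(C)C)(C(=O)OC(C)(C)C)O1 | intermediate
14 | tert-butyl (2R)-2-[2-(tert-butyldiphenylsilyloxy)ethyl]-6-iodo-7-oxo-2,3,4,7-tetrahydrooxepine-2-carboxylate | O=C1C(I)=CCC[C@@](CCO[Si](c2ccccc2)(c2ccccc2)C(C)(C)C)(C(=O)OC(C)(C)C)O1 | intermediate
15 | 5-bromo-2-methylpent-2-ene | CC(C)=CCCBr | starting material
16 | (2E)-5-bromo-2-methylpent-2-en-1-ol | C/C(=C\CCBr)CO | intermediate
17 | (2E)-5-bromo-1-(methoxymethoxy)-2-methylpent-2-ene | C/C(=C\CCBr)COCOC | intermediate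
18 | [(3E)-5-(methoxymethoxy)-4-methylpent-3-en-1-yl]zinc bromide | C/C(=C\CC[Zn]Br)COCOC | intermediate (not isolated)
19 | tert-butyl (2R)-2-[2-(tert-butyldiphenylsilyloxy)ethyl]-6-[(3E)-5-(methoxymethoxy)-4-methylpent-3-en-1-yl]-7-oxo-2,3,4,7-tetrahydrooxepine-2-carboxylate | C/C(=C\CCC1=CCC[C@@](CCO[Si](c2ccccc2)(c2ccccc2)C(C)(C)C)(C(=O)OC(C)(C)C)OC1=O)COCOC | intermediate
20 | tert-butyl (2R)-2-[2-(tert-butyldiphenylsilyloxy)ethyl]-7-[(diisobutylalumanyl)oxy]-6-[(3E)-5-(methoxymethoxy)-4-methylpent-3-en-1-yl]-2,3,4,7-tetrahydrooxepine-2-carboxylate (aluminium hemiacetal) | C/C(=C\CCC1=CCC[C@@](CCO[Si](c2ccccc2)(c2ccccc2)C(C)(C)C)(C(=O)OC(C)(C)C)OC1O[Al](CC(C)C)CC(C)C)COCOC | intermediate (not isolated)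
21 | tert-butyl (2R)-7-acetoxy-2-[2-(tert-butyldiphenylsilyloxy)ethyl]-6-[(3E)-5-(methoxymethoxy)-4-methylpent-3-en-1-yl]-2,3,4,7-tetrahydrooxepine-2-carboxylate | C/C(=C\CCC1=CCC[C@@](CCO[Si](c2ccccc2)(c2ccccc2)C(C)(C)C)(C(=O)OC(C)(C)C)OC1OC(C)=O)COCOC | intermediate
22 | (2R)-2-(tert-butoxycarbonyl)-2-[2-(tert-butyldiphenylsilyloxy)ethyl]-6-[(3E)-5-(methoxymethoxy)-4-methylpent-3-en-1-yl]-3,4-dihydro-2H-oxepin-1-ium (oxocarbenium ion) | C/C(=C\CCC1=CCC[C@@](CCO[Si](c2ccccc2)(c2ccccc2)C(C)(C)C)(C(=O)OC(C)(C)C)[O+]=C1)COCOC | intermediate (not isolated)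
23 | tert-butyl (2R)-2-[2-(tert-butyldiphenylsilyloxy)ethyl]-6-[(3E)-5-(methoxymethoxy)-4-methylpent-3-en-1-yl]-2,3,4,7-tetrahydrooxepine-2-carboxylate | C/C(=C\CCC1=CCC[C@@](CCO[Si](c2ccccc2)(c2ccccc2)C(C)(C)C)(C(=O)OC(C)(C)C)OC1)COCOC | intermediate
24 | tert-butyl (2R)-2-(2-hydroxyethyl)-6-[(3E)-5-(methoxymethoxy)-4-methylpent-3-en-1-yl]-2,3,4,7-tetrahydrooxepine-2-carboxylate | C/C(=C\CCC1=CCC[C@@](CCO)(C(=O)OC(C)(C)C)OC1)COCOC | intermediate
25 | tert-butyl (2R)-6-[(3E)-5-(methoxymethoxy)-4-methylpent-3-en-1-yl]-2-(2-oxoethyl)-2,3,4,7-tetrahydrooxepine-2-carboxylate | C/C(=C\CCC1=CCC[C@@](CC=O)(C(=O)OC(C)(C)C)OC1)COCOC | intermediate (not isolated)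
26 | 2-[(2R)-2-(tert-butoxycarbonyl)-6-[(3E)-5-(methoxymethoxy)-4-methylpent-3-en-1-yl]-2,3,4,7-tetrahydrooxepin-2-yl]acetic acid | C/C(=C\CCC1=CCC[C@@](CC(=O)O)(C(=O)OC(C)(C)C)OC1)COCOC | intermediate
27 | tert-butyl (2R)-2-[2-(1H-imidazol-1-yl)-2-oxoethyl]-6-[(3E)-5-(methoxymethoxy)-4-methylpent-3-en-1-yl]-2,3,4,7-tetrahydrooxepine-2-carboxylate (acyl imidazole) | C/C(=C\CCC1=CCC[C@@](CC(=O)n2ccnc2)(C(=O)OC(C)(C)C)OC1)COCOC | intermediate (not isolated)
28 | tert-butyl (2R)-2-{2-[methoxy(methyl)amino]-2-oxoethyl}-6-[(3E)-5-(methoxymethoxy)-4-methylpent-3-en-1-yl]-2,3,4,7-tetrahydrooxepine-2-carboxylate | C/C(=C\CCC1=CCC[C@@](CC(=O)N(C)OC)(C(=O)OC(C)(C)C)OC1)COCOC | intermediate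
29 | hydroquinone (benzene-1,4-diol) | Oc1ccc(O)cc1 | starting material
30 | 1,4-bis(methoxymethoxy)benzene | COCOc1ccc(OCOC)cc1 | intermediate
31 | [2,5-bis(methoxymethoxy)phenyl]lithium | [Li]c1cc(OCOC)ccc1OCOC | intermediate (not isolated)
32 | lithium alkoxide of tert-butyl (2R)-2-{2-[2,5-bis(methoxymethoxy)phenyl]-2-hydroxy-2-[methoxy(methyl)amino]ethyl}-6-[(3E)-5-(methoxymethoxy)-4-methylpent-3-en-1-yl]-2,3,4,7-tetrahydrooxepine-2-carboxylate (tetrahedral adduct) | C/C(=C\CCC1=CCC[C@@](CC(O[Li])(N(C)OC)c2cc(OCOC)ccc2OCOC)(C(=O)OC(C)(C)C)OC1)COCOC | intermediate (not isolated)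
33 | tert-butyl (2R)-2-{2-[2,5-bis(methoxymethoxy)phenyl]-2-oxoethyl}-6-[(3E)-5-(methoxymethoxy)-4-methylpent-3-en-1-yl]-2,3,4,7-tetrahydrooxepine-2-carboxylate | C/C(=C\CCC1=CCC[C@@](CC(=O)c2cc(OCOC)ccc2OCOC)(C(=O)OC(C)(C)C)OC1)COCOC | intermediate
34 | (2R)-2-[2-(2,5-dihydroxyphenyl)-2-oxoethyl]-6-[(3E)-5-hydroxy-4-methylpent-3-en-1-yl]-2,3,4,7-tetrahydrooxepine-2-carboxylic acid | C/C(=C\CCC1=CCC[C@@](CC(=O)c2cc(O)ccc2O)(C(=O)O)OC1)CO | target

## Step count and least certain steps

Total: 19 steps. Longest linear sequence: 16 steps from 1 (steps 1 to 8, 11 to 16, 18 and 19); steps 9 and 10 (side chain) and step 17 (arene) are side branches.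

Step 5 (key step). What may go wrong is migration of the C6 methylene in place of C2, since the ester on C2 lowers its migratory aptitude. Oxygen insertion at the hindered, electron-poor ketone may also be slow, in which case acid-induced loss of the tert-butyl ester or of the silyl ether can overtake it. The fallback keeps the disconnection but changes how the oxygen is delivered: from 7, bis(trimethylsilyl) peroxide with catalytic Me3SiOTf in CH2Cl2 at −78 to −40 °C activates the ketone, not the peroxide, and passes through a silylated Criegee adduct with no carboxylic acid in the flask, returning to the route at 9. No new compound is made (F0). If the wrong carbon migrates under both sets of conditions, the strategy offers no rescue at this stage.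

Step 1. Incomplete facial discrimination of the enolate would lower the enantiomeric purity, and because every later compound has a single stereocentre and is unlikely to crystallise, the purity reached here is carried to the end. The fallback changes the mode of asymmetric induction: from 1, alkylation with allyl bromide under chiral phase-transfer catalysis (a C2-symmetric spiro binaphthyl quaternary ammonium bromide, CsOH·H2O, toluene, low temperature), a method developed on tert-butyl 2-oxocycloalkanecarboxylates, returning at 3. No new compound is made (F0).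

Step 8. Addition of the amine to C5 may be slow because a conjugated lactone is a weaker acceptor than an enone, so the iodination may stall. The fallback replaces addition–elimination of an amine by halogen addition and dehydrohalogenation. From 13, Br2 in CH2Cl2 gives the trans-dibromide tert-butyl (2R)-5,6-dibromo-2-[2-(tert-butyldiphenylsilyloxy)ethyl]-7-oxooxepane-2-carboxylate F1, and Et3N eliminates HBr to give the bromo lactone tert-butyl (2R)-6-bromo-2-[2-(tert-butyldiphenylsilyloxy)ethyl]-7-oxo-2,3,4,7-tetrahydrooxepine-2-carboxylate F2. F2 is coupled with the alkylzinc 18 as in step 11 and returns at 19.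

Step 12 (with step 13). The tetrahedral aluminium intermediate may open the ring before it is acetylated and then take up a second hydride, and hydride may also attack the tert-butyl ester. In step 13, hydride capture at C5 of the conjugated cation is a further, smaller risk. The fallback gives up trapping the tetrahedral intermediate. From 19, excess iBu2AlH at −78 °C reduces the lactone fully to the diol tert-butyl (2R,5Z,9E)-2-[2-(tert-butyldiphenylsilyloxy)ethyl]-2-hydroxy-6-(hydroxymethyl)-11-(methoxymethoxy)-10-methylundeca-5,9-dienoate F3. MnO2 oxidises only the allylic alcohol to the hydroxy enal tert-butyl (2R,5Z,9E)-2-[2-(tert-butyldiphenylsilyloxy)ethyl]-6-formyl-2-hydroxy-11-(methoxymethoxy)-10-methylundeca-5,9-dienoate F4. Reductive etherification with Et3SiH and Me3SiOTf at −78 °C closes the ring and returns at 23.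

Step 18. The aryllithium may deprotonate the CH2 next to the amide, which would be followed by β-elimination of the ring oxygen and ring opening; addition to a carbonyl next to a quaternary carbon may also be slow. The fallback changes the electrophile to an aldehyde and the nucleophile to a less basic organometallic. From 24, Dess–Martin periodinane buffered with NaHCO3 gives the aldehyde 25, now isolated. The aryllithium 31 is transmetalated with CeCl3 to [2,5-bis(methoxymethoxy)phenyl]cerium dichloride F5, which adds at −78 °C to give the carbinol tert-butyl (2R)-2-{2-[2,5-bis(methoxymethoxy)phenyl]-2-hydroxyethyl}-6-[(3E)-5-(methoxymethoxy)-4-methylpent-3-en-1-yl]-2,3,4,7-tetrahydrooxepine-2-carboxylate F6. The reaction is quenched cold to prevent lactonisation onto the ester, and a second Dess–Martin oxidation returns at 33.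

Step 19. Several processes threaten the product once the groups are off: alkylation of the liberated hydroquinone by formaldehyde-derived electrophiles, ionisation or acylation of the allylic alcohol in strong acid, acid-promoted opening of the β-alkoxy ketone followed by chromanone formation, and air oxidation of the hydroquinone. The fallback splits the deprotection into two steps with different mechanisms. From 33, ZnBr2 and n-PrSH in CH2Cl2 at 0 °C remove the three MOM groups by Lewis-acid-assisted thiol capture, so that no free formaldehyde equivalent and no strong Brønsted acid are present, giving the tert-butyl ester of the target, tert-butyl (2R)-2-[2-(2,5-dihydroxyphenyl)-2-oxoethyl]-6-[(3E)-5-hydroxy-4-methylpent-3-en-1-yl]-2,3,4,7-tetrahydrooxepine-2-carboxylate F7. The ester is then cleaved alone with 85% aqueous H3PO4 in toluene at room temperature, returning at 34.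

## Further compounds

F0 | step 5 | none | none
F0 | step 1 | none | none
F1 | step 8 | tert-butyl (2R)-5,6-dibromo-2-[2-(tert-butyldiphenylsilyloxy)ethyl]-7-oxooxepane-2-carboxylate | O=C1C(Br)C(Br)CC[C@@](CCO[Si](c2ccccc2)(c2ccccc2)C(C)(C)C)(C(=O)OC(C)(C)C)O1
F2 | step 8 | tert-butyl (2R)-6-bromo-2-[2-(tert-butyldiphenylsilyloxy)ethyl]-7-oxo-2,3,4,7-tetrahydrooxepine-2-carboxylate | O=C1C(Br)=CCC[C@@](CCO[Si](c2ccccc2)(c2ccccc2)C(C)(C)C)(C(=O)OC(C)(C)C)O1
F3 | step 12 | tert-butyl (2R,5Z,9E)-2-[2-(tert-butyldiphenylsilyloxy)ethyl]-2-hydroxy-6-(hydroxymethyl)-11-(methoxymethoxy)-10-methylundeca-5,9-dienoate | C/C(=C\CC/C(CO)=C/CC[C@@](O)(CCO[Si](c1ccccc1)(c1ccccc1)C(C)(C)C)C(=O)OC(C)(C)C)COCOC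
F4 | step 12 | tert-butyl (2R,5Z,9E)-2-[2-(tert-butyldiphenylsilyloxy)ethyl]-6-formyl-2-hydroxy-11-(methoxymethoxy)-10-methylundeca-5,9-dienoate | C/C(=C\CC/C(C=O)=C/CC[C@@](O)(CCO[Si](c1ccccc1)(c1ccccc1)C(C)(C)C)C(=O)OC(C)(C)C)COCOC
F5 | step 18 | [2,5-bis(methoxymethoxy)phenyl]cerium dichloride | Cl[Ce](Cl)c1cc(OCOC)ccc1OCOC
F6 | step 18 | tert-butyl (2R)-2-{2-[2,5-bis(methoxymethoxy)phenyl]-2-hydroxyethyl}-6-[(3E)-5-(methoxymethoxy)-4-methylpent-3-en-1-yl]-2,3,4,7-tetrahydrooxepine-2-carboxylate | C/C(=C\CCC1=CCC[C@@](CC(O)c2cc(OCOC)ccc2OCOC)(C(=O)OC(C)(C)C)OC1)COCOC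
F7 | step 19 | tert-butyl (2R)-2-[2-(2,5-dihydroxyphenyl)-2-oxoethyl]-6-[(3E)-5-hydroxy-4-methylpent-3-en-1-yl]-2,3,4,7-tetrahydrooxepine-2-carboxylate | C/C(=C\CCC1=CCC[C@@](CC(=O)c2cc(O)ccc2O)(C(=O)OC(C)(C)C)OC1)CO
A1 | alternative 1 | tert-butyl (2R)-2-{2-[2-bromo-6-hydroxy-3-(methoxymethoxy)phenyl]-2-oxoethyl}-6-[(3E)-5-(methoxymethoxy)-4-methylpent-3-en-1-yl]-2,3,4,7-tetrahydrooxepine-2-carboxylate | C/C(=C\CCC1=CCC[C@@](CC(=O)c2c(Br)c(OCOC)ccc2O)(C(=O)OC(C)(C)C)OC1)COCOC
A2 | alternative 1 | 2-[(2R)-2-(tert-butoxycarbonyl)-6-[(3E)-5-(methoxymethoxy)-4-methylpent-3-en-1-yl]-2,3,4,7-tetrahydrooxepin-2-yl]acetic acid | C/C(=C\CCC1=CCC[C@@](CC(=O)O)(C(=O)OC(C)(C)C)OC1)COCOC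
A3 | alternative 1 | 3-bromo-4-(methoxymethoxy)-2-(trimethylsilyl)phenyl trifluoromethanesulfonate | COCOc1ccc(OS(=O)(=O)C(F)(F)F)c([Si](C)(C)C)c1Br
A4 | alternative 2 | tert-butyl (2R)-2-{2-[2,5-bis(methoxymethoxy)phenyl]-2-oxoethyl}-6-[(3E)-5-(methoxymethoxy)-4-methylpent-3-en-1-yl]-2,3,4,7-tetrahydrooxepine-2-carboxylate | C/C(=C\CCC1=CCC[C@@](CC(=O)c2cc(OCOC)ccc2OCOC)(C(=O)OC(C)(C)C)OC1)COCOC
A5 | alternative 2 | tert-butyl (2E)-4-[2,5-bis(methoxymethoxy)phenyl]-2-[(3Z,7E)-4-(hydroxymethyl)-9-(methoxymethoxy)-8-methylnona-3,7-dien-1-yl]-4-oxobut-2-enoate | COCOc1ccc(OCOC)c(c1)C(=O)/C=C(\CC/C=C(\CO)CC/C=C(\C)COCOC)C(=O)OC(C)(C)C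
A6 | alternative 3 | 2-tert-butyl 6-methyl (2R)-2-[2-(tert-butyldiphenylsilyloxy)ethyl]-2,3-dihydrooxepine-2,6-dicarboxylate | COC(=O)C=1C=CC[C@@](CCO[Si](c2ccccc2)(c2ccccc2)C(C)(C)C)(C(=O)OC(C)(C)C)OC=1
A7 | alternative 3 | tert-butyl (2R)-2-[2-(tert-butyldiphenylsilyloxy)ethyl]-2,3-dihydrofuran-2-carboxylate | C1=CC[C@@](CCO[Si](c2ccccc2)(c2ccccc2)C(C)(C)C)(C(=O)OC(C)(C)C)O1
A8 | alternative 3 | methyl propiolate (methyl prop-2-ynoate) | C#CC(=O)OC
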